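Ring C is cut at O1–C8a and C4–C4a, exploiting that in ring A the ether oxygen O1 (on C8a) and the carbonyl carbon C4 (on C4a) are ortho, with the C5 oxygen next to C4a and only H8 next to C8a: the addition pattern of a 3-alkoxyaryne. In one operation an aryne takes up the oxygen of an (S)-β-oxy ester at C8a and the resulting C4a anion attacks the ester carbonyl, closing ring C with C2 untouched. The precursors are a 2-silylaryl triflate made from a mirror-symmetric phenol, carrying both MOM ethers and the C6 prenyl group, and the (S)-hydroxy ester of ring B, used as its trimethylsilyl ether so that fluoride alone unmasks both partners.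

Key step: step 13

Assumption: flavanone numbering is used throughout (ring A holds C4a–C8a, ring B is the aryl group on C2, ring C is the pyranone), and the (S,S)-TsDPEN ligand is taken to give the (S)-carbinol as it does with simple aryl alkyl ketones.

Step 1
Reactants: 1 phloroglucinol
Product: 2 3,5-bis(methoxymethoxy)phenol
Conditions: MOMCl (2.0 equiv), i-Pr2NEt, DMF/CH2Cl2, 0 °C → rt; chromatography
Reagents that add atoms: chloromethyl methyl ether (MOMCl), COCCl
Why: Williamson-type O-alkylation of three equivalent phenols with two equivalents of the chloromethyl ether should give the bis-ether as the main component of a statistical mixture, from which the mono- and tris-ethers are separated by polarity.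

Step 2
Reactants: 2 3,5-bis(methoxymethoxy)phenol
Product: 3 [3,5-bis(methoxymethoxy)phenoxy]tri(propan-2-yl)silane
Conditions: TIPSCl, imidazole, DMF, rt
Reagents that add atoms: chlorotri(propan-2-yl)silane (TIPSCl), CC(C)[Si](Cl)(C(C)C)C(C)C
Why: Imidazole-mediated O-silylation of the one free phenol installs a bulky, non-coordinating group that closes its two ortho positions to alkyllithiums in the next step.

Step 3
Reactants: 3 [3,5-bis(methoxymethoxy)phenoxy]tri(propan-2-yl)silane; 4 1-bromo-3-methylbut-2-ene (prenyl bromide)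
Product: 6 [3,5-bis(methoxymethoxy)-4-(3-methylbut-2-en-1-yl)phenoxy]tri(propan-2-yl)silane, via aryllithium 5 (not isolated)
Conditions: n-BuLi, THF, 0 °C; then CuI (10 mol%), 4, –78 °C → rt
Reagents that add atoms: none
Why: Directed ortho-metalation removes the one ring proton flanked by two MOM ethers (the positions beside the bulky silyl ether are shielded), and CuI-catalysed allylic substitution by this hindered aryl nucleophile takes place at the primary carbon of 4 to give the linear prenyl arene.

Step 4
Reactants: 6 [3,5-bis(methoxymethoxy)-4-(3-methylbut-2-en-1-yl)phenoxy]tri(propan-2-yl)silane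
Product: 7 3,5-bis(methoxymethoxy)-4-(3-methylbut-2-en-1-yl)phenol
Conditions: TBAF, AcOH, THF, 0 °C
Reagents that add atoms: none
Why: Buffered fluoride desilylation frees the phenol without touching the MOM acetals or the alkene and gives a phenol with a mirror plane through C1 and C4, so that its two ortho positions are equivalent.

Step 5
Reactants: 7 3,5-bis(methoxymethoxy)-4-(3-methylbut-2-en-1-yl)phenol
Product: 8 3,5-bis(methoxymethoxy)-4-(3-methylbut-2-en-1-yl)phenyl N-(propan-2-yl)carbamate
Conditions: i-PrNCO, Et3N (cat.), CH2Cl2, rt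
Reagents that add atoms: isopropyl isocyanate, CC(C)N=C=O
Why: Base-catalysed addition of the phenol to the isocyanate (carbamoylation) gives the N-isopropyl carbamate, a strong ortho-directing group that can later be removed under mild base.

Step 6
Reactants: 8 3,5-bis(methoxymethoxy)-4-(3-methylbut-2-en-1-yl)phenyl N-(propan-2-yl)carbamate
Product: 12 3,5-bis(methoxymethoxy)-4-(3-methylbut-2-en-1-yl)-2-(trimethylsilyl)phenyl N-(propan-2-yl)carbamate, via N-silyl carbamate 9 (not isolated), via ortho-lithiated carbamate 10 (not isolated), via N-silyl C-silyl carbamate 11 (not isolated)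
Conditions: TBSOTf, TMEDA, Et2O, 0 °C → rt; then n-BuLi, TMEDA, –78 °C; then TMSCl, –78 °C → rt; aq. NH4Cl
Reagents that add atoms: chlorotrimethylsilane (TMSCl), C[Si](C)(C)Cl
Why: Directed ortho-metalation of the N-silylated carbamate removes a proton between the carbamate and a MOM ether, the two such positions being equivalent by symmetry, and silyl quench followed by hydrolysis of the labile N–Si bond on work-up gives the C-silyl carbamate.

Step 7
Reactants: 12 3,5-bis(methoxymethoxy)-4-(3-methylbut-2-en-1-yl)-2-(trimethylsilyl)phenyl N-(propan-2-yl)carbamate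
Product: 14 3,5-bis(methoxymethoxy)-4-(3-methylbut-2-en-1-yl)-2-(trimethylsilyl)phenyl trifluoromethanesulfonate, via silylphenol 13 (not isolated)
Conditions: Et2NH, DBU, MeCN, 40 °C; then PhNTf2, rt
Reagents that add atoms: N-phenylbis(trifluoromethanesulfonimide) (PhNTf2), O=S(=O)(N(c1ccccc1)S(=O)(=O)C(F)(F)F)C(F)(F)F
Why: DBU induces E1cB loss of isopropyl isocyanate from the N–H carbamate (trapped by Et2NH as a urea) and the phenoxide so released is O-triflated in the same flask by the triflimide, conditions that leave the aryl–silicon bond in place.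

Step 8
Reactants: 15 4-hydroxyacetophenone; 4 1-bromo-3-methylbut-2-ene (prenyl bromide)
Product: 16 1-[4-hydroxy-3-(3-methylbut-2-en-1-yl)phenyl]ethan-1-one
Conditions: 10% aq. KOH, rt; chromatography
Reagents that add atoms: none
Why: Ortho C-alkylation of the ambident phenoxide (C-allylation of a phenol) is favoured in water where the oxygen is hydrogen-bonded, the para position is blocked by the acetyl group, and the O-prenyl ether and the doubly alkylated phenol are removed by chromatography.

Step 9
Reactants: 16 1-[4-hydroxy-3-(3-methylbut-2-en-1-yl)phenyl]ethan-1-one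
Product: 17 1-[4-(methoxymethoxy)-3-(3-methylbut-2-en-1-yl)phenyl]ethan-1-one
Conditions: MOMCl, i-Pr2NEt, CH2Cl2, 0 °C → rt
Reagents that add atoms: chloromethyl methyl ether (MOMCl), COCCl
Why: O-alkylation of the phenol as its MOM acetal removes the acidic proton before the enolate chemistry and matches the protecting groups of ring A for a single final deprotection.

Step 10
Reactants: 17 1-[4-(methoxymethoxy)-3-(3-methylbut-2-en-1-yl)phenyl]ethan-1-one
Product: 18 methyl 3-[4-(methoxymethoxy)-3-(3-methylbut-2-en-1-yl)phenyl]-3-oxopropanoate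
Conditions: NaH, (MeO)2CO, THF, reflux; AcOH quench
Reagents that add atoms: dimethyl carbonate, COC(=O)OC
Why: Crossed Claisen condensation of the methyl ketone enolate with dimethyl carbonate is driven to completion by irreversible deprotonation of the β-keto ester product.

Step 11
Reactants: 18 methyl 3-[4-(methoxymethoxy)-3-(3-methylbut-2-en-1-yl)phenyl]-3-oxopropanoate
Product: 19 methyl (3S)-3-hydroxy-3-[4-(methoxymethoxy)-3-(3-methylbut-2-en-1-yl)phenyl]propanoate
Conditions: RuCl[(S,S)-TsDPEN](p-cymene) (1 mol%), HCO2H/Et3N azeotrope, 30 °C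
Reagents that add atoms: none
Why: Noyori–Ikariya asymmetric transfer hydrogenation should reduce the aryl ketone through the outer-sphere transition state in which the aryl group lies under the η6-arene, so that hydride reaches one face and sets C3 as (S), while the isolated trisubstituted alkene, the ester and the MOM ether are inert to the ruthenium hydride.

Step 12
Reactants: 19 methyl (3S)-3-hydroxy-3-[4-(methoxymethoxy)-3-(3-methylbut-2-en-1-yl)phenyl]propanoate
Product: 20 methyl (3S)-3-[4-(methoxymethoxy)-3-(3-methylbut-2-en-1-yl)phenyl]-3-[(trimethylsilyl)oxy]propanoate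
Conditions: TMSCl, imidazole, CH2Cl2, 0 °C; filtration, evaporation
Reagents that add atoms: chlorotrimethylsilane (TMSCl), C[Si](C)(C)Cl
Why: O-silylation of the secondary alcohol replaces the only acidic proton of the nucleophile by a fluoride-labile group without touching the stereocenter.

Step 13
Reactants: 14 3,5-bis(methoxymethoxy)-4-(3-methylbut-2-en-1-yl)-2-(trimethylsilyl)phenyl trifluoromethanesulfonate; 20 methyl (3S)-3-[4-(methoxymethoxy)-3-(3-methylbut-2-en-1-yl)phenyl]-3-[(trimethylsilyl)oxy]propanoate
Product: 24 (2S)-5,7-bis(methoxymethoxy)-2-[4-(methoxymethoxy)-3-(3-methylbut-2-en-1-yl)phenyl]-6-(3-methylbut-2-en-1-yl)-2,3-dihydro-4H-chromen-4-one, via potassium alkoxide 21 (not isolated), via aryne 22 (not isolated), via aryl anion adduct 23 (not isolated)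
Conditions: KF (3 equiv), 18-crown-6 (3 equiv), THF, –20 °C → 0 °C; 20 (1.3 equiv), slow addition of 14; pH 7 buffer quench
Reagents that add atoms: none
Why: Proposed new method: fluoride cleaves the O–SiMe3 bond of 20 to give alkoxide 21 and, by attack on the aryl–SiMe3 group with loss of triflate, releases aryne 22; the alkoxide oxygen adds to the aryne carbon remote from the C5 methoxymethoxy group (the future C8a), the aryl anion 23 so formed at C4a adds to the ester carbonyl six atoms away and methoxide is expelled, which makes O1–C8a and C4–C4a in one operation. The closest known reaction types are the fluoride-triggered annulation of salicylate esters with arynes to xanthones and the insertion of arynes into carboxylic acid derivatives with acyl shift, both of which rest on capture of an ortho aryl anion by a tethered carbonyl group. Ring C closes by a 6-exo-trig anionic acyl substitution. No stereocenter is created and none of the four bonds at C2 is broken, so the (S) configuration from step 11 is carried through. The regioselectivity needed (oxygen to C8a, carbon to C4a) is secured by the alkoxy group at C5 beside the triple bond, which directs the nucleophile to the distal carbon and stabilises the anion next to it, and because phenol 7 is mirror-symmetric only the 6-prenyl isomer can arise. Proton capture by the aryl anion and base-induced opening of the flavanone are countered by the silyl ether design: no O–H or N–H donor is present, and the expelled methoxide is trapped by Me3SiF or by excess 20 as MeOSiMe3.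

Step 14
Reactants: 24 (2S)-5,7-bis(methoxymethoxy)-2-[4-(methoxymethoxy)-3-(3-methylbut-2-en-1-yl)phenyl]-6-(3-methylbut-2-en-1-yl)-2,3-dihydro-4H-chromen-4-one
Product: 25 (2S)-5,7-dihydroxy-2-[4-hydroxy-3-(3-methylbut-2-en-1-yl)phenyl]-6-(3-methylbut-2-en-1-yl)-2,3-dihydro-4H-chromen-4-one
Conditions: 3 M aq. HCl, MeOH, rt → 40 °C
Reagents that add atoms: none
Why: Acid-catalysed transacetalisation with methanol (MOM solvolysis) removes all three acetals as dimethoxymethane under conditions mild enough to leave both prenyl groups, the C2–O1 bond and hence the (2S) centre untouched.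

Compound list
1 | phloroglucinol (benzene-1,3,5-triol) | Oc1cc(O)cc(O)c1 | starting material
2 | 3,5-bis(methoxymethoxy)phenol | COCOc1cc(O)cc(OCOC)c1 | intermediate
3 | [3,5-bis(methoxymethoxy)phenoxy]tri(propan-2-yl)silane | COCOc1cc(OCOC)cc(O[Si](C(C)C)(C(C)C)C(C)C)c1 | intermediate
4 | 1-bromo-3-methylbut-2-ene (prenyl bromide) | CC(C)=CCBr | starting material
5 | [2,6-bis(methoxymethoxy)-4-{[tri(propan-2-yl)silyl]oxy}phenyl]lithium (not isolated) | COCOc1cc(O[Si](C(C)C)(C(C)C)C(C)C)cc(OCOC)c1[Li] | intermediate
6 | [3,5-bis(methoxymethoxy)-4-(3-methylbut-2-en-1-yl)phenoxy]tri(propan-2-yl)silane | COCOc1cc(O[Si](C(C)C)(C(C)C)C(C)C)cc(OCOC)c1CC=C(C)C | intermediate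
7 | 3,5-bis(methoxymethoxy)-4-(3-methylbut-2-en-1-yl)phenol | COCOc1cc(O)cc(OCOC)c1CC=C(C)C | intermediate
8 | 3,5-bis(methoxymethoxy)-4-(3-methylbut-2-en-1-yl)phenyl N-(propan-2-yl)carbamate | COCOc1cc(OC(=O)NC(C)C)cc(OCOC)c1CC=C(C)C | intermediate
9 | 3,5-bis(methoxymethoxy)-4-(3-methylbut-2-en-1-yl)phenyl N-[tert-butyl(dimethyl)silyl]-N-(propan-2-yl)carbamate (not isolated) | COCOc1cc(OC(=O)N(C(C)C)[Si](C)(C)C(C)(C)C)cc(OCOC)c1CC=C(C)C | intermediate
10 | 2-lithio derivative of 9, lithium between the carbamate oxygen and a MOM ether (not isolated) | COCOc1cc(OC(=O)N(C(C)C)[Si](C)(C)C(C)(C)C)c([Li])c(OCOC)c1CC=C(C)C | intermediate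
11 | 3,5-bis(methoxymethoxy)-4-(3-methylbut-2-en-1-yl)-2-(trimethylsilyl)phenyl N-[tert-butyl(dimethyl)silyl]-N-(propan-2-yl)carbamate (not isolated) | COCOc1cc(OC(=O)N(C(C)C)[Si](C)(C)C(C)(C)C)c([Si](C)(C)C)c(OCOC)c1CC=C(C)C | intermediate
12 | 3,5-bis(methoxymethoxy)-4-(3-methylbut-2-en-1-yl)-2-(trimethylsilyl)phenyl N-(propan-2-yl)carbamate | COCOc1cc(OC(=O)NC(C)C)c([Si](C)(C)C)c(OCOC)c1CC=C(C)C | intermediate
13 | 3,5-bis(methoxymethoxy)-4-(3-methylbut-2-en-1-yl)-2-(trimethylsilyl)phenol (present as its phenoxide, not isolated) | COCOc1cc(O)c([Si](C)(C)C)c(OCOC)c1CC=C(C)C | intermediate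
14 | 3,5-bis(methoxymethoxy)-4-(3-methylbut-2-en-1-yl)-2-(trimethylsilyl)phenyl trifluoromethanesulfonate | COCOc1cc(OS(=O)(=O)C(F)(F)F)c([Si](C)(C)C)c(OCOC)c1CC=C(C)C | intermediate
15 | 4-hydroxyacetophenone | CC(=O)c1ccc(O)cc1 | starting material
16 | 1-[4-hydroxy-3-(3-methylbut-2-en-1-yl)phenyl]ethan-1-one | CC(=O)c1ccc(O)c(CC=C(C)C)c1 | intermediate
17 | 1-[4-(methoxymethoxy)-3-(3-methylbut-2-en-1-yl)phenyl]ethan-1-one | CC(=O)c1ccc(OCOC)c(CC=C(C)C)c1 | intermediate
18 | methyl 3-[4-(methoxymethoxy)-3-(3-methylbut-2-en-1-yl)phenyl]-3-oxopropanoate | COC(=O)CC(=O)c1ccc(OCOC)c(CC=C(C)C)c1 | intermediate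
19 | methyl (3S)-3-hydroxy-3-[4-(methoxymethoxy)-3-(3-methylbut-2-en-1-yl)phenyl]propanoate | CC(C)=CCc1cc([C@@H](O)CC(=O)OC)ccc1OCOC | intermediate
20 | methyl (3S)-3-[4-(methoxymethoxy)-3-(3-methylbut-2-en-1-yl)phenyl]-3-[(trimethylsilyl)oxy]propanoate | CC(C)=CCc1cc([C@@H](O[Si](C)(C)C)CC(=O)OC)ccc1OCOC | intermediate
21 | potassium (1S)-3-methoxy-1-[4-(methoxymethoxy)-3-(3-methylbut-2-en-1-yl)phenyl]-3-oxopropan-1-olate (not isolated) | CC(C)=CCc1cc([C@@H]([O-])CC(=O)OC)ccc1OCOC.[K+] | intermediate
22 | 3,5-bis(methoxymethoxy)-4-(3-methylbut-2-en-1-yl)-1,2-didehydrobenzene (aryne, not isolated) | COCOC1=CC#CC(OCOC)=C1CC=C(C)C | intermediate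
23 | aryl potassium adduct: methyl (3S)-3-[3,5-bis(methoxymethoxy)-4-(3-methylbut-2-en-1-yl)-2-potassiophenoxy]-3-[4-(methoxymethoxy)-3-(3-methylbut-2-en-1-yl)phenyl]propanoate (not isolated) | CC(C)=CCc1cc([C@@H](Oc2cc(OCOC)c(CC=C(C)C)c(OCOC)c2[K])CC(=O)OC)ccc1OCOC | intermediate
24 | (2S)-5,7-bis(methoxymethoxy)-2-[4-(methoxymethoxy)-3-(3-methylbut-2-en-1-yl)phenyl]-6-(3-methylbut-2-en-1-yl)-2,3-dihydro-4H-chromen-4-one | CC(C)=CCc1cc([C@@H]2CC(=O)c3c(cc(OCOC)c(CC=C(C)C)c3OCOC)O2)ccc1OCOC | intermediate
25 | (2S)-5,7-dihydroxy-2-[4-hydroxy-3-(3-methylbut-2-en-1-yl)phenyl]-6-(3-methylbut-2-en-1-yl)-2,3-dihydro-4H-chromen-4-one | CC(C)=CCc1cc([C@@H]2CC(=O)c3c(cc(O)c(CC=C(C)C)c3O)O2)ccc1O | target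

Total step count: 14 (steps 1–7 to silyl triflate 14, steps 8–12 to silyl ether 20, step 13, step 14).
Longest linear sequence: 9 steps (steps 1–7, 13 and 14, from phloroglucinol).

Steps most likely to fail

Step 13 (proposed new method). The aryl anion may be lost to proton or silyl transfer before it reaches the ester, the liberated alkoxide may fragment by retro-aldol cleavage before it is arylated, or C2 may be scrambled by base-induced opening of ring C. The fallback uses known chemistry, sets out from 19 and 14 and returns at 24. Mesylation of 19 and elimination (MsCl, Et3N, then DBU) should give the methyl cinnamate F1, and LiOH saponification the cinnamic acid F2. Heating F2 with 14 and CsF in THF at 125 °C, the known insertion of arynes into the C–O bond of carboxylic acids with acyl shift, should give the 2'-hydroxychalcone F3 with the same regiochemistry at the aryne. NaOAc in refluxing EtOH closes F3 by oxa-Michael addition to the racemic flavanone F4. Preparative HPLC on a chiral stationary phase then delivers 24; the (2R)-antipode F5 is re-equilibrated with base through F3 and recycled.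

Step 6. The base may deprotonate the benzylic and allylic CH2 of the prenyl group instead of the ring, or the silyl triflate may strip a MOM acetal. The fallback sets out from 7 and returns at 14 without a carbamate. NBS in CH2Cl2 at –78 °C should brominate one of the two equivalent ortho positions of the very electron-rich ring faster than it attacks the alkene, giving the bromophenol F6. HMDS converts it into the aryl trimethylsilyl ether F7. n-BuLi at –100 °C then effects bromine–lithium exchange and 1,3 O→C silyl migration (retro-Brook rearrangement) to the lithium phenoxide of 13, which is triflated in the flask with Tf2O to give 14.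

Step 8. O-alkylation and double alkylation of the phenoxide may outrun mono C-alkylation. The fallback sets out from 15 and returns at 17 with the ring position fixed by a halogen. Ring bromination (NBS, cat. NH4OAc, MeCN) gives 3-bromo-4-hydroxyacetophenone F8, and MOMCl/i-Pr2NEt gives its MOM ether F9. Stille coupling of F9 with tributyl(3-methylbut-2-en-1-yl)stannane (Pd(PPh3)4, DMF, 100 °C) should form the aryl–CH2 bond at the less hindered allyl terminus and give 17.

Further compounds
F1 | step 13 | methyl (2E)-3-[4-(methoxymethoxy)-3-(3-methylbut-2-en-1-yl)phenyl]prop-2-enoate | COC(=O)/C=C/c1ccc(OCOC)c(CC=C(C)C)c1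
F2 | step 13 | (2E)-3-[4-(methoxymethoxy)-3-(3-methylbut-2-en-1-yl)phenyl]prop-2-enoic acid | OC(=O)/C=C/c1ccc(OCOC)c(CC=C(C)C)c1
F3 | step 13 | (2E)-1-[6-hydroxy-2,4-bis(methoxymethoxy)-3-(3-methylbut-2-en-1-yl)phenyl]-3-[4-(methoxymethoxy)-3-(3-methylbut-2-en-1-yl)phenyl]prop-2-en-1-one | CC(C)=CCc1cc(/C=C/C(=O)c2c(O)cc(OCOC)c(CC=C(C)C)c2OCOC)ccc1OCOC
F4 | step 13 | racemic 5,7-bis(methoxymethoxy)-2-[4-(methoxymethoxy)-3-(3-methylbut-2-en-1-yl)phenyl]-6-(3-methylbut-2-en-1-yl)-2,3-dihydro-4H-chromen-4-one | CC(C)=CCc1cc(C2CC(=O)c3c(cc(OCOC)c(CC=C(C)C)c3OCOC)O2)ccc1OCOC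
F5 | step 13 | (2R)-5,7-bis(methoxymethoxy)-2-[4-(methoxymethoxy)-3-(3-methylbut-2-en-1-yl)phenyl]-6-(3-methylbut-2-en-1-yl)-2,3-dihydro-4H-chromen-4-one | CC(C)=CCc1cc([C@H]2CC(=O)c3c(cc(OCOC)c(CC=C(C)C)c3OCOC)O2)ccc1OCOC
F6 | step 6 | 2-bromo-3,5-bis(methoxymethoxy)-4-(3-methylbut-2-en-1-yl)phenol | COCOc1cc(O)c(Br)c(OCOC)c1CC=C(C)C
F7 | step 6 | [2-bromo-3,5-bis(methoxymethoxy)-4-(3-methylbut-2-en-1-yl)phenoxy]trimethylsilane | COCOc1cc(O[Si](C)(C)C)c(Br)c(OCOC)c1CC=C(C)C
F8 | step 8 | 1-(3-bromo-4-hydroxyphenyl)ethan-1-one | CC(=O)c1ccc(O)c(Br)c1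
F9 | step 8 | 1-[3-bromo-4-(methoxymethoxy)phenyl]ethan-1-one | CC(=O)c1ccc(OCOC)c(Br)c1
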